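**Retrosynthetic overview**
1. The target is the erythro-(7R,8S) guaiacylglycerol 8-O-4′ acetosyringone ether; the last disconnection is removal of an isobutyrate from the ring A phenol.
2. The C9 alcohol comes from an aldehyde (borohydride, same flask). The C7–C8 bond comes from a D-proline enamine anti-aldol of (4-acetyl-2,6-dimethoxyphenoxy)acetaldehyde with vanillin isobutyrate, which sets both stereocentres.
3. The aryloxyacetaldehyde comes from acetosyringone and bromoacetaldehyde diethyl acetal (O-alkylation, then acetal hydrolysis).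
4. No ring is formed: ring B is bought as acetosyringone and ring A as vanillin isobutyrate.

Assumption: lignan numbering is used (C7 benzylic carbinol, C8 ether carbon, C9 CH2OH); the SMILES reads as (7R,8S), the erythro (anti) isomer; acetosyringone, bromoacetaldehyde diethyl acetal, vanillin isobutyrate and D-proline are bought.

**Step 1**
Reactants: 1 acetosyringone, 1-(4-hydroxy-3,5-dimethoxyphenyl)ethan-1-one; 2 bromoacetaldehyde diethyl acetal, 2-bromo-1,1-diethoxyethane
Product: 4 (4-acetyl-2,6-dimethoxyphenoxy)acetaldehyde, via diethyl acetal 3 (not isolated)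
Conditions: K2CO3 (2 equiv), KI (0.1 equiv), DMF, 110 °C, 16 h; cool, then 2 M aq HCl (excess), THF, 50 °C, 2 h
Reagents that add atoms: water, O
Why: Williamson ether synthesis (iodide-assisted SN2 of the acidic, hindered phenoxide on the primary bromide) followed by acid-catalysed acetal hydrolysis; the aryl methyl ketone and methyl ethers are inert to carbonate and dilute acid, and no stereocentre is formed.

**Step 2**
Reactants: 4 (4-acetyl-2,6-dimethoxyphenoxy)acetaldehyde; 5 vanillin isobutyrate, 4-formyl-2-methoxyphenyl 2-methylpropanoate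
Product: 7 4-[(1R,2S)-2-(4-acetyl-2,6-dimethoxyphenoxy)-1,3-dihydroxypropyl]-2-methoxyphenyl 2-methylpropanoate, via anti-aldol aldehyde 6 (not isolated)
Conditions: 5 (3 equiv), D-proline (20 mol%), DMF, 4 °C, 4 added by syringe pump over 24 h, then 24 h; then CH2Cl2/MeOH 2:1, NaBH4 (1.5 equiv), −60 °C, 1 h; acetone, then AcOH
Reagents that add atoms: none
Why: Proposed new method: D-proline condenses only with the aldehyde of 4 (the aryl methyl ketone does not form an enamine here) to give the (E)-enamine, which adds to the Si face of the non-enolisable, ester-activated aldehyde 5 through the mirror image of the Houk–List hydrogen-bonded chair transition state of L-proline, forming the C7–C8 bond anti-selectively and giving (2R,3R)-6; slow addition of 4 into excess 5 suppresses donor self-aldol, and NaBH4 at −60 °C then reduces the aldehydes but not the aryl ketone or aryl ester before C8 can epimerise (the C8 descriptor changes from R to S only because CH2OH ranks below C7 whereas CHO ranked above it); the closest known reaction type is the proline-catalysed direct cross-aldol of α-alkoxy- and α-silyloxyacetaldehyde donors and of simple alkanals with aromatic aldehydes, and the new element, to my knowledge undescribed, is an α-aryloxyacetaldehyde donor paired with an aromatic aldehyde acceptor.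

**Step 3**
Reactants: 7 4-[(1R,2S)-2-(4-acetyl-2,6-dimethoxyphenoxy)-1,3-dihydroxypropyl]-2-methoxyphenyl 2-methylpropanoate
Product: 8 1-{4-{[(1R,2S)-1,3-dihydroxy-1-(4-hydroxy-3-methoxyphenyl)propan-2-yl]oxy}-3,5-dimethoxyphenyl}ethan-1-one (target)
Conditions: K2CO3 (20 mol%), MeOH, 0 °C to rt, 3 h; aq NH4Cl
Reagents that add atoms: none
Why: Base-catalysed transesterification (methanolysis) cleaves only the aryl ester because aryloxide is the better leaving group; the ketone, the aryl ethers and both stereocentres (no acidic C–H and no retro-aldol path in the 1,3-diol) are untouched at or below room temperature.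

**Compound list**
1 | acetosyringone, 1-(4-hydroxy-3,5-dimethoxyphenyl)ethan-1-one | CC(=O)c1cc(OC)c(O)c(OC)c1 | starting material
2 | bromoacetaldehyde diethyl acetal, 2-bromo-1,1-diethoxyethane | CCOC(CBr)OCC | starting material
3 | 1-[4-(2,2-diethoxyethoxy)-3,5-dimethoxyphenyl]ethan-1-one | CCOC(COc1c(OC)cc(C(C)=O)cc1OC)OCC | intermediate
4 | (4-acetyl-2,6-dimethoxyphenoxy)acetaldehyde | O=CCOc1c(OC)cc(C(C)=O)cc1OC | intermediate
5 | vanillin isobutyrate, 4-formyl-2-methoxyphenyl 2-methylpropanoate | CC(C)C(=O)Oc1ccc(C=O)cc1OC | starting material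
6 | 4-[(1R,2R)-2-(4-acetyl-2,6-dimethoxyphenoxy)-1-hydroxy-3-oxopropyl]-2-methoxyphenyl 2-methylpropanoate | COc1cc([C@@H](O)[C@H](C=O)Oc2c(OC)cc(C(C)=O)cc2OC)ccc1OC(=O)C(C)C | intermediate
7 | 4-[(1R,2S)-2-(4-acetyl-2,6-dimethoxyphenoxy)-1,3-dihydroxypropyl]-2-methoxyphenyl 2-methylpropanoate | COc1cc([C@@H](O)[C@H](CO)Oc2c(OC)cc(C(C)=O)cc2OC)ccc1OC(=O)C(C)C | intermediate
8 | 1-{4-{[(1R,2S)-1,3-dihydroxy-1-(4-hydroxy-3-methoxyphenyl)propan-2-yl]oxy}-3,5-dimethoxyphenyl}ethan-1-one | COc1cc([C@@H](O)[C@H](CO)Oc2c(OC)cc(C(C)=O)cc2OC)ccc1O | target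

**Total step count:** 3. **Longest linear sequence:** 3 (1 → 4 → 7 → 8).

**Steps most likely to fail**

Step 2 (highest risk, the new cross-aldol). The donor may self-condense, the acceptor may be too slow, the anti/syn ratio may be modest (about 4:1 to 10:1 expected by analogy, so 7 must be separated from its threo isomer by chromatography or crystallisation), and the aryl ester may slowly acylate the catalyst. The fallback uses only known chemistry, sets out from 1 and comes back at 8; it is the classical ketone route to arylglycerol β-aryl ethers and obtains the enantiomer by resolution, not by asymmetric catalysis. Phenol 1 is alkylated with bought 2-bromo-1-[4-(benzyloxy)-3-methoxyphenyl]ethan-1-one (K2CO3, acetone, rt) to give 2-(4-acetyl-2,6-dimethoxyphenoxy)-1-[4-(benzyloxy)-3-methoxyphenyl]ethan-1-one F2. Hydroxymethylation at the doubly activated CH2 (aq formaldehyde, K2CO3, dioxane, rt) gives racemic 2-(4-acetyl-2,6-dimethoxyphenoxy)-1-[4-(benzyloxy)-3-methoxyphenyl]-3-hydroxypropan-1-one F3. Hydroxyl-directed reduction of the β-hydroxy ketone only (Me4NBH(OAc)3, MeCN/AcOH, −20 °C; the acetyl group has no directing hydroxyl) and chromatographic removal of the threo isomer give racemic erythro 1-{4-{[1-[4-(benzyloxy)-3-methoxyphenyl]-1,3-dihydroxypropan-2-yl]oxy}-3,5-dimethoxyphenyl}ethan-1-one F4. Preparative chromatography on a cellulose tris(3,5-dimethylphenylcarbamate) phase gives its (1R,2S) enantiomer, 1-{4-{[(1R,2S)-1-[4-(benzyloxy)-3-methoxyphenyl]-1,3-dihydroxypropan-2-yl]oxy}-3,5-dimethoxyphenyl}ethan-1-one F5. Hydrogenolysis (H2 1 atm, Pd/C, EtOAc, rt) gives 8.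

Step 1. The di-ortho-substituted phenoxide may alkylate the β-branched bromide only sluggishly at 110 °C, and 4 may isolate partly as its hydrate. The fallback sets out from 1 and comes back at 4. Allylation (allyl bromide, K2CO3, acetone, reflux) gives 1-[3,5-dimethoxy-4-(prop-2-en-1-yloxy)phenyl]ethan-1-one F1. Ozonolysis (O3, CH2Cl2/MeOH, −78 °C, Sudan red 7B as end-point indicator to spare the electron-rich ring; then Me2S) gives 4.

Step 3. If forced, the phenoxide para to the benzylic carbinol can expel hydroxide to a quinone methide, which would scramble C7 or give the C7 methyl ether. The fallback sets out from 4 and comes back at 8; it changes the protecting group so that the final unmasking is neutral. Vanillin and allyl chloroformate (K2CO3, acetone, 0 °C) give 4-formyl-2-methoxyphenyl prop-2-en-1-yl carbonate F6. The same D-proline aldol and NaBH4 reduction with 4 give, via the aldehyde 4-[(1R,2R)-2-(4-acetyl-2,6-dimethoxyphenoxy)-1-hydroxy-3-oxopropyl]-2-methoxyphenyl prop-2-en-1-yl carbonate F7, the diol 4-[(1R,2S)-2-(4-acetyl-2,6-dimethoxyphenoxy)-1,3-dihydroxypropyl]-2-methoxyphenyl prop-2-en-1-yl carbonate F8. Pd(PPh3)4 (zerovalent palladium, 2 mol%) and morpholine in THF at rt give 8.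

**Further compounds**
F1 | step 1 | 1-[3,5-dimethoxy-4-(prop-2-en-1-yloxy)phenyl]ethan-1-one | C=CCOc1c(OC)cc(C(C)=O)cc1OC
F2 | step 2 | 2-(4-acetyl-2,6-dimethoxyphenoxy)-1-[4-(benzyloxy)-3-methoxyphenyl]ethan-1-one | COc1cc(C(=O)COc2c(OC)cc(C(C)=O)cc2OC)ccc1OCc1ccccc1
F3 | step 2 | racemic 2-(4-acetyl-2,6-dimethoxyphenoxy)-1-[4-(benzyloxy)-3-methoxyphenyl]-3-hydroxypropan-1-one | COc1cc(C(=O)C(CO)Oc2c(OC)cc(C(C)=O)cc2OC)ccc1OCc1ccccc1
F4 | step 2 | racemic erythro 1-{4-{[1-[4-(benzyloxy)-3-methoxyphenyl]-1,3-dihydroxypropan-2-yl]oxy}-3,5-dimethoxyphenyl}ethan-1-one, (1R,2S) and (1S,2R) 1:1 | COc1cc([C@@H](O)[C@H](CO)Oc2c(OC)cc(C(C)=O)cc2OC)ccc1OCc1ccccc1.COc1cc([C@H](O)[C@@H](CO)Oc2c(OC)cc(C(C)=O)cc2OC)ccc1OCc1ccccc1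
F5 | step 2 | 1-{4-{[(1R,2S)-1-[4-(benzyloxy)-3-methoxyphenyl]-1,3-dihydroxypropan-2-yl]oxy}-3,5-dimethoxyphenyl}ethan-1-one | COc1cc([C@@H](O)[C@H](CO)Oc2c(OC)cc(C(C)=O)cc2OC)ccc1OCc1ccccc1
F6 | step 3 | 4-formyl-2-methoxyphenyl prop-2-en-1-yl carbonate | COc1cc(C=O)ccc1OC(=O)OCC=C
F7 | step 3 | 4-[(1R,2R)-2-(4-acetyl-2,6-dimethoxyphenoxy)-1-hydroxy-3-oxopropyl]-2-methoxyphenyl prop-2-en-1-yl carbonate | COc1cc([C@@H](O)[C@H](C=O)Oc2c(OC)cc(C(C)=O)cc2OC)ccc1OC(=O)OCC=C
F8 | step 3 | 4-[(1R,2S)-2-(4-acetyl-2,6-dimethoxyphenoxy)-1,3-dihydroxypropyl]-2-methoxyphenyl prop-2-en-1-yl carbonate | COc1cc([C@@H](O)[C@H](CO)Oc2c(OC)cc(C(C)=O)cc2OC)ccc1OC(=O)OCC=C
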